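**Retrosynthetic overview**

1. Target ⇐ desilylation and O‑demethylation ⇐ 11‑membered carbocycle, closed last by ring‑closing metathesis between the butenyl group on the decalin and the allyl group on the spirocycle.
2. Metathesis substrate ⇐ C3‑lithiated methyl tetronate of spirotetronate fragment B + decalin aldehyde fragment A, then oxidation of the carbinol to the ketone.
3. Fragment A (both decalin rings at once) ⇐ catalytic enantioselective intramolecular Diels–Alder reaction of a tetraenal ⇐ Julia–Kocienski union of an (S)‑citronellol‑derived enal with an Evans‑derived tetrazolyl sulfone.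
4. Fragment B ⇐ cyclohexene ring first (auxiliary‑controlled Diels–Alder, Saegusa oxidation, dienolate allylation then methylation), tetronate ring second (propiolate addition, methoxide‑induced cyclisation).
5. Ring order: cyclohexene of B and decalin of A in parallel → spirotetronate → macrocycle.

Assumption: the target is taken exactly as drawn; by my reading of the SMILES the ring methyl of the decalin (C6) is cis to H‑4a and therefore axial on the trans‑decalin. TBS = tert‑butyldimethylsilyl, TIPS = triisopropylsilyl.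

**Fragment A**

Step 1
Reactants: 1 (R)-4-benzyl-1,3-oxazolidin-2-one; 2 (E)-but-2-enoyl chloride
Product: 3 (R)-4-benzyl-3-[(E)-but-2-enoyl]-1,3-oxazolidin-2-one
Conditions: n-BuLi, THF, −78 °C; then 2, −78 to 0 °C
Reagents that add atoms: none
Why: N‑acylation of the lithiated Evans auxiliary by the acid chloride; no stereocentre is formed.

Step 2
Reactants: 3 (R)-4-benzyl-3-[(E)-but-2-enoyl]-1,3-oxazolidin-2-one
Product: 4 (R)-4-benzyl-3-[(2R)-2-methylbut-3-enoyl]-1,3-oxazolidin-2-one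
Conditions: NaN(SiMe3)2, THF, −78 °C; MeI, −78 to −40 °C
Reagents that add atoms: iodomethane (CI)
Why: Deconjugative Evans alkylation: γ‑deprotonation gives the chelated (Z)‑dienolate, which is methylated at Cα on the face opposite the benzyl group, setting the (R) methyl‑bearing centre of the later side chain.

Step 3
Reactants: 4 (R)-4-benzyl-3-[(2R)-2-methylbut-3-enoyl]-1,3-oxazolidin-2-one
Product: 5 (2R)-2-methylbut-3-en-1-ol
Conditions: LiBH4, H2O (1 equiv), Et2O, 0 °C (volatile product kept in solution)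
Reagents that add atoms: none
Why: Reductive cleavage of the N‑acyl oxazolidinone to the primary alcohol without touching the α‑stereocentre; the auxiliary is recovered.

Step 4
Reactants: 5 (2R)-2-methylbut-3-en-1-ol
Product: 6 5-{[(2R)-2-methylbut-3-en-1-yl]sulfanyl}-1-phenyl-1H-tetrazole
Conditions: 1-phenyl-1H-tetrazole-5-thiol, PPh3, DIAD, THF, 0 °C to rt
Reagents that add atoms: 1-phenyl-1H-tetrazole-5-thiol (Sc1nnnn1-c1ccccc1)
Why: Mitsunobu thioetherification at the primary carbon; the adjacent stereocentre is not involved.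

Step 5
Reactants: 6 5-{[(2R)-2-methylbut-3-en-1-yl]sulfanyl}-1-phenyl-1H-tetrazole
Product: 7 5-{[(2R)-2-methylbut-3-en-1-yl]sulfonyl}-1-phenyl-1H-tetrazole
Conditions: 30% H2O2, (NH4)6Mo7O24·4H2O (10 mol %), EtOH, 0 °C to rt
Reagents that add atoms: hydrogen peroxide (OO)
Why: Molybdate‑catalysed oxidation of the sulfide to the sulfone, which leaves the monosubstituted alkene alone.

Step 6
Reactants: 8 (S)-citronellol [(3S)-3,7-dimethyloct-6-en-1-ol]; 9 ethyl 2-(triphenyl-λ5-phosphanylidene)propanoate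
Product: 11 ethyl (2E,6S)-8-hydroxy-2,6-dimethyloct-2-enoate, via (4S)-6-hydroxy-4-methylhexanal 10 (not isolated)
Conditions: O3, CH2Cl2, −78 °C; PPh3, −78 °C to rt; then 9, rt
Reagents that add atoms: none
Why: Ozonolysis of the trisubstituted alkene followed by Wittig olefination with a stabilised ylide gives the (E)‑2‑methyl enoate; the C6 methyl stereocentre comes unchanged from citronellol.

Step 7
Reactants: 11 ethyl (2E,6S)-8-hydroxy-2,6-dimethyloct-2-enoate
Product: 12 ethyl (2E,6S)-2,6-dimethyl-8-oxooct-2-enoate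
Conditions: TEMPO (10 mol %), PhI(OAc)2, CH2Cl2, rt
Reagents that add atoms: none
Why: Oxoammonium (TEMPO) oxidation of the primary alcohol stops at the aldehyde and does not epimerise the β‑stereocentre.

Step 8
Reactants: 12 ethyl (2E,6S)-2,6-dimethyl-8-oxooct-2-enoate; 13 2-(triphenyl-λ5-phosphanylidene)acetaldehyde
Product: 14 ethyl (2E,6S,8E)-2,6-dimethyl-10-oxodeca-2,8-dienoate
Conditions: toluene, 80 °C
Reagents that add atoms: none
Why: Wittig two‑carbon homologation with the stabilised formyl ylide reacts only with the aliphatic aldehyde and gives the (E)‑enal.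

Step 9
Reactants: 14 ethyl (2E,6S,8E)-2,6-dimethyl-10-oxodeca-2,8-dienoate; 7 5-{[(2R)-2-methylbut-3-en-1-yl]sulfonyl}-1-phenyl-1H-tetrazole
Product: 15 ethyl (2E,6S,8E,10E,12R)-2,6,12-trimethyltetradeca-2,8,10,13-tetraenoate
Conditions: 7, KN(SiMe3)2, DME, −60 °C; then 14, −60 °C to rt
Reagents that add atoms: none
Why: Julia–Kocienski olefination of the enal with the phenyltetrazolyl sulfone forms the second diene double bond with (E) preference and carries the (R) side‑chain centre in intact.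

Step 10
Reactants: 15 ethyl (2E,6S,8E,10E,12R)-2,6,12-trimethyltetradeca-2,8,10,13-tetraenoate
Product: 16 (2E,6S,8E,10E,12R)-2,6,12-trimethyltetradeca-2,8,10,13-tetraen-1-ol
Conditions: i-Bu2AlH (2.2 equiv), CH2Cl2, −78 °C
Reagents that add atoms: none
Why: 1,2‑Reduction of the conjugated ester to the allylic alcohol with retention of all alkene geometries.

Step 11
Reactants: 16 (2E,6S,8E,10E,12R)-2,6,12-trimethyltetradeca-2,8,10,13-tetraen-1-ol
Product: 17 (2E,6S,8E,10E,12R)-2,6,12-trimethyltetradeca-2,8,10,13-tetraenal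
Conditions: TEMPO (10 mol %), PhI(OAc)2, CH2Cl2, 0 °C to rt
Reagents that add atoms: none
Why: Mild TEMPO oxidation of the allylic alcohol gives the (E)‑2‑methyl enal without isomerising the diene.

Step 12
Reactants: 17 (2E,6S,8E,10E,12R)-2,6,12-trimethyltetradeca-2,8,10,13-tetraenal
Product: 18 (1S,2S,4aS,6S,8aR)-2-[(2R)-but-3-en-2-yl]-1,6-dimethyl-1,2,4a,5,6,7,8,8a-octahydronaphthalene-1-carbaldehyde
Conditions: (S)-3,3-diphenyl-1-(2-methylphenyl)tetrahydro-1H,3H-pyrrolo[1,2-c][1,3,2]oxazaborole·HNTf2 (20 mol %), CH2Cl2, −78 to −40 °C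
Reagents that add atoms: none
Why: Intramolecular Diels–Alder reaction through the formyl‑endo, tether‑anti transition state gives the trans‑decalin, with C1, C2, C4a and C8a fixed relative to each other by the (E,E,E) geometry and in the absolute sense by the oxazaborolidinium catalyst (diene on the re face of the enal α‑carbon); the citronellol‑derived C6 methyl must sit axial in the chair‑like tether, so this is a mismatched case whose dr rests on the catalyst.

**Fragment B**

Step 13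
Reactants: 1 (R)-4-benzyl-1,3-oxazolidin-2-one; 19 bromoacetyl bromide
Product: 20 (R)-4-benzyl-3-(2-bromoacetyl)-1,3-oxazolidin-2-one
Conditions: n-BuLi, THF, −78 °C; then 19
Reagents that add atoms: none
Why: N‑acylation of the lithiated oxazolidinone by the more reactive acyl bromide terminus.

Step 14
Reactants: 20 (R)-4-benzyl-3-(2-bromoacetyl)-1,3-oxazolidin-2-one
Product: 21 diethyl {2-[(4R)-4-benzyl-2-oxo-1,3-oxazolidin-3-yl]-2-oxoethyl}phosphonate
Conditions: P(OEt)3, neat, 60 °C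
Reagents that add atoms: triethyl phosphite (CCOP(OCC)OCC)
Why: Michaelis–Arbuzov reaction of the α‑bromo imide gives the phosphonate for a later Horner–Wadsworth–Emmons reaction.

Step 15
Reactants: 22 methyl (3R)-3-hydroxybutanoate
Product: 23 methyl (3R)-3-[(tert-butyldimethylsilyl)oxy]butanoate
Conditions: TBSCl, imidazole, DMF, rt
Reagents that add atoms: tert-butyldimethylsilyl chloride (C[Si](C)(Cl)C(C)(C)C)
Why: Silylation of the chiral‑pool secondary alcohol, which becomes the side‑chain carbinol centre of the target.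

Step 16
Reactants: 23 methyl (3R)-3-[(tert-butyldimethylsilyl)oxy]butanoate
Product: 24 (3R)-3-[(tert-butyldimethylsilyl)oxy]butanal
Conditions: i-Bu2AlH (1.05 equiv), CH2Cl2, −78 °C
Reagents that add atoms: none
Why: Low‑temperature half‑reduction of the ester stops at the aldehyde through the stable tetrahedral aluminium acetal.

Step 17
Reactants: 24 (3R)-3-[(tert-butyldimethylsilyl)oxy]butanal; 21 diethyl {2-[(4R)-4-benzyl-2-oxo-1,3-oxazolidin-3-yl]-2-oxoethyl}phosphonate
Product: 25 (R)-4-benzyl-3-[(2E,5R)-5-[(tert-butyldimethylsilyl)oxy]hex-2-enoyl]-1,3-oxazolidin-2-one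
Conditions: LiCl, i-Pr2NEt, MeCN, rt
Reagents that add atoms: none
Why: Masamune–Roush Horner–Wadsworth–Emmons olefination gives the (E)‑enoyl imide under conditions mild enough for the β‑silyloxy aldehyde.

Step 18
Reactants: 26 but-3-en-2-one
Product: 27 2-[(triisopropylsilyl)oxy]buta-1,3-diene
Conditions: TIPSOTf, Et3N, Et2O, 0 °C
Reagents that add atoms: triisopropylsilyl trifluoromethanesulfonate (CC(C)[Si](OS(=O)(=O)C(F)(F)F)(C(C)C)C(C)C)
Why: Soft enolisation and O‑silylation of the methyl ketone gives the robust 2‑silyloxy diene.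

Step 19
Reactants: 25 (R)-4-benzyl-3-[(2E,5R)-5-[(tert-butyldimethylsilyl)oxy]hex-2-enoyl]-1,3-oxazolidin-2-one; 27 2-[(triisopropylsilyl)oxy]buta-1,3-diene
Product: 28 (R)-4-benzyl-3-{[(1R,6R)-6-[(2R)-2-(TBS-oxy)propyl]-4-(TIPS-oxy)cyclohex-3-en-1-yl]carbonyl}-1,3-oxazolidin-2-one
Conditions: Et2AlCl (1.4 equiv), CH2Cl2, −78 to −30 °C
Reagents that add atoms: none
Why: Evans auxiliary‑controlled Diels–Alder reaction: the chelated s‑cis enoyl imide is attacked by the nucleophilic diene terminus at the β‑carbon ("para" regiochemistry) on the face opposite the benzyl group, which sets the side‑chain‑bearing ring carbon (R).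

Step 20
Reactants: 28 (R)-4-benzyl-3-{[(1R,6R)-6-[(2R)-2-(TBS-oxy)propyl]-4-(TIPS-oxy)cyclohex-3-en-1-yl]carbonyl}-1,3-oxazolidin-2-one
Product: 29 methyl (1R,6R)-6-[(2R)-2-(TBS-oxy)propyl]-4-(TIPS-oxy)cyclohex-3-ene-1-carboxylate
Conditions: NaOMe (0.3 equiv), MeOH/THF, 0 °C
Reagents that add atoms: methanol (CO)
Why: Methoxide‑catalysed exocyclic methanolysis of the imide gives the methyl ester and returns the auxiliary; the TIPS enol ether survives.

Step 21
Reactants: 29 methyl (1R,6R)-6-[(2R)-2-(TBS-oxy)propyl]-4-(TIPS-oxy)cyclohex-3-ene-1-carboxylate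
Product: 30 methyl (1S,6R)-6-[(2R)-2-(TBS-oxy)propyl]-4-oxocyclohex-2-ene-1-carboxylate
Conditions: Pd(OAc)2 (1.05 equiv), MeCN, rt
Reagents that add atoms: none
Why: Saegusa–Ito oxidation of the regiodefined silyl enol ether places the enone double bond between C2 and C3.

Step 22
Reactants: 30 methyl (1S,6R)-6-[(2R)-2-(TBS-oxy)propyl]-4-oxocyclohex-2-ene-1-carboxylate
Product: 31 methyl (6R)-4-oxo-3-(prop-2-en-1-yl)-6-[(2R)-2-(TBS-oxy)propyl]cyclohex-1-ene-1-carboxylate (C3 epimers)
Conditions: NaH (1.0 equiv), THF, 0 °C; allyl bromide (1.05 equiv)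
Reagents that add atoms: allyl bromide (C=CCBr)
Why: Hagemann‑ester‑type vinylogous alkylation: the γ‑proton is removed and the extended enolate is allylated α to the ketone, moving the alkene into conjugation with the ester (the C3 configuration is not yet relevant).

Step 23
Reactants: 31 methyl (6R)-4-oxo-3-(prop-2-en-1-yl)-6-[(2R)-2-(TBS-oxy)propyl]cyclohex-1-ene-1-carboxylate
Product: 32 methyl (3R,6R)-3-methyl-4-oxo-3-(prop-2-en-1-yl)-6-[(2R)-2-(TBS-oxy)propyl]cyclohex-1-ene-1-carboxylate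
Conditions: NaH (1.1 equiv), THF/DMF, 0 °C; MeI
Reagents that add atoms: iodomethane (CI)
Why: Second dienolate alkylation: methyl iodide attacks C3 axially and anti to the C6 side chain, which is held pseudoaxial by allylic strain with the ester‑bearing sp2 carbon, so the quaternary centre forms with allyl cis to the side chain.

Step 24
Reactants: 32 methyl (3R,6R)-3-methyl-4-oxo-3-(prop-2-en-1-yl)-6-[(2R)-2-(TBS-oxy)propyl]cyclohex-1-ene-1-carboxylate; 33 methyl propiolate
Product: 34 methyl (3R,4S,6R)-4-hydroxy-4-(3-methoxy-3-oxoprop-1-yn-1-yl)-3-methyl-3-(prop-2-en-1-yl)-6-[(2R)-2-(TBS-oxy)propyl]cyclohex-1-ene-1-carboxylate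
Conditions: 33, LiN(SiMe3)2, THF, −78 °C; then 32, −78 °C
Reagents that add atoms: none
Why: 1,2‑Addition of the lithium acetylide to the ketone from the face away from the pseudoaxial C6 side chain (the other face suffers a 1,3‑diaxial clash) sets the future spiro carbon with oxygen cis to the side chain.

Step 25
Reactants: 34 methyl (3R,4S,6R)-4-hydroxy-4-(3-methoxy-3-oxoprop-1-yn-1-yl)-3-methyl-3-(prop-2-en-1-yl)-6-[(2R)-2-(TBS-oxy)propyl]cyclohex-1-ene-1-carboxylate
Product: 35 methyl (5S,6R,9R)-4-methoxy-6-methyl-2-oxo-6-(prop-2-en-1-yl)-9-[(2R)-2-(TBS-oxy)propyl]-1-oxaspiro[4.5]deca-3,7-diene-8-carboxylate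
Conditions: NaOMe (0.2 equiv), MeOH, rt
Reagents that add atoms: methanol (CO)
Why: Conjugate addition of methoxide to the ynoate followed by lactonisation of the tertiary alkoxide builds the 4‑methoxybutenolide (methyl tetronate) without touching the stereocentres.

Step 26
Reactants: 35 methyl (5S,6R,9R)-4-methoxy-6-methyl-2-oxo-6-(prop-2-en-1-yl)-9-[(2R)-2-(TBS-oxy)propyl]-1-oxaspiro[4.5]deca-3,7-diene-8-carboxylate
Product: 36 (5S,6R,9R)-8-(hydroxymethyl)-4-methoxy-6-methyl-6-(prop-2-en-1-yl)-9-[(2R)-2-(TBS-oxy)propyl]-1-oxaspiro[4.5]deca-3,7-dien-2-one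
Conditions: i-Bu2AlH (2.3 equiv), CH2Cl2, −78 °C
Reagents that add atoms: none
Why: The conjugated methyl ester is reduced to the allylic alcohol faster than the electron‑rich vinylogous carbonate of the methyl tetronate at −78 °C.

Step 27
Reactants: 36 (5S,6R,9R)-8-(hydroxymethyl)-4-methoxy-6-methyl-6-(prop-2-en-1-yl)-9-[(2R)-2-(TBS-oxy)propyl]-1-oxaspiro[4.5]deca-3,7-dien-2-one
Product: 37 (5S,6R,9R)-8-[(TBS-oxy)methyl]-4-methoxy-6-methyl-6-(prop-2-en-1-yl)-9-[(2R)-2-(TBS-oxy)propyl]-1-oxaspiro[4.5]deca-3,7-dien-2-one (fragment B)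
Conditions: TBSCl, imidazole, DMF, rt
Reagents that add atoms: tert-butyldimethylsilyl chloride (C[Si](C)(Cl)C(C)(C)C)
Why: Silylation of the primary allylic alcohol so that no acidic O–H interferes with the tetronate lithiation.

**Union and endgame**

Step 28
Reactants: 37 fragment B (spirocyclic methyl tetronate); 18 decalin aldehyde
Product: 38 carbinol from C3 of the tetronate of 37 and the formyl carbon of 18 (mixture of carbinol epimers)
Conditions: 37, LiN(i-Pr)2, THF, −78 °C; then 18, −78 to −40 °C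
Reagents that add atoms: none
Why: C3 lithiation of the 4‑methoxybutenolide and 1,2‑addition to the non‑enolisable neopentyl aldehyde joins the fragments; the new carbinol centre is removed in the next step.

Step 29
Reactants: 38 coupled carbinol
Product: 39 3-acyl-4-methoxy tetronate ketone carrying the vinyl and allyl termini
Conditions: Dess–Martin periodinane, CH2Cl2, rt
Reagents that add atoms: none
Why: Dess–Martin oxidation of the hindered secondary alcohol gives the acyl tetronate ketone without affecting the alkenes or silyl ethers.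

Step 30
Reactants: 39 acyl tetronate ketone
Product: 40 macrocyclic bis-TBS methyl tetronate with the new (E) double bond in the 11-membered ring
Conditions: RuCl2(=CHPh)(PCy3)(H2IMes) (second-generation Grubbs catalyst, 15 mol %), CH2Cl2 (1 mM), 40 °C
Reagents that add atoms: none
Why: Ring‑closing metathesis of the two monosubstituted alkenes (the ring and trisubstituted alkenes do not react) closes the 11‑membered carbocycle, and the (E) alkene is expected to be the less strained isomer in this rigid ring.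

Step 31
Reactants: 40 macrocyclic bis-TBS methyl tetronate
Product: 41 macrocyclic bis-TBS 3-acyl tetronic acid
Conditions: LiCl, DMSO, 50 °C; dilute HCl work-up
Reagents that add atoms: none
Why: Chloride demethylates the vinylogous methyl ester by SN2 attack at the methyl group and frees the acyl tetronic acid.

Step 32
Reactants: 41 macrocyclic bis-TBS 3-acyl tetronic acid
Product: 42 target compound
Conditions: HF·pyridine, THF/pyridine, 0 °C to rt
Reagents that add atoms: none
Why: Fluoride‑mediated cleavage of both silyl ethers under mildly acidic conditions that the acyl tetronic acid tolerates.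

**Compound list**

1 | (R)-4-benzyl-1,3-oxazolidin-2-one | O=C1N[C@H](Cc2ccccc2)CO1 | starting material
2 | (E)-but-2-enoyl chloride | C/C=C/C(Cl)=O | starting material
3 | (R)-4-benzyl-3-[(E)-but-2-enoyl]-1,3-oxazolidin-2-one | C/C=C/C(=O)N1C(=O)OC[C@H]1Cc1ccccc1 | intermediate
4 | (R)-4-benzyl-3-[(2R)-2-methylbut-3-enoyl]-1,3-oxazolidin-2-one | C=C[C@@H](C)C(=O)N1C(=O)OC[C@H]1Cc1ccccc1 | intermediate
5 | (2R)-2-methylbut-3-en-1-ol | C=C[C@@H](C)CO | intermediate
6 | 5-{[(2R)-2-methylbut-3-en-1-yl]sulfanyl}-1-phenyl-1H-tetrazole | C=C[C@@H](C)CSc1nnnn1-c1ccccc1 | intermediate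
7 | 5-{[(2R)-2-methylbut-3-en-1-yl]sulfonyl}-1-phenyl-1H-tetrazole | C=C[C@@H](C)CS(=O)(=O)c1nnnn1-c1ccccc1 | intermediate
8 | (S)-citronellol | C[C@H](CCO)CCC=C(C)C | starting material
9 | ethyl 2-(triphenyl-λ5-phosphanylidene)propanoate | CCOC(=O)C(C)=P(c1ccccc1)(c1ccccc1)c1ccccc1 | starting material
10 | (4S)-6-hydroxy-4-methylhexanal (formed in situ) | C[C@H](CCO)CCC=O | intermediate
11 | ethyl (2E,6S)-8-hydroxy-2,6-dimethyloct-2-enoate | C[C@H](CCO)CC/C=C(\C)C(=O)OCC | intermediate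
12 | ethyl (2E,6S)-2,6-dimethyl-8-oxooct-2-enoate | C[C@H](CC=O)CC/C=C(\C)C(=O)OCC | intermediate
13 | 2-(triphenyl-λ5-phosphanylidene)acetaldehyde | O=CC=P(c1ccccc1)(c1ccccc1)c1ccccc1 | starting material
14 | ethyl (2E,6S,8E)-2,6-dimethyl-10-oxodeca-2,8-dienoate | C[C@H](C/C=C/C=O)CC/C=C(\C)C(=O)OCC | intermediate
15 | ethyl (2E,6S,8E,10E,12R)-2,6,12-trimethyltetradeca-2,8,10,13-tetraenoate | C[C@H](C/C=C/C=C/[C@H](C)C=C)CC/C=C(\C)C(=O)OCC | intermediate
16 | (2E,6S,8E,10E,12R)-2,6,12-trimethyltetradeca-2,8,10,13-tetraen-1-ol | C[C@H](C/C=C/C=C/[C@H](C)C=C)CC/C=C(\C)CO | intermediate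
17 | (2E,6S,8E,10E,12R)-2,6,12-trimethyltetradeca-2,8,10,13-tetraenal | C[C@H](C/C=C/C=C/[C@H](C)C=C)CC/C=C(\C)C=O | intermediate
18 | (1S,2S,4aS,6S,8aR)-2-[(2R)-but-3-en-2-yl]-1,6-dimethyl-1,2,4a,5,6,7,8,8a-octahydronaphthalene-1-carbaldehyde (fragment A) | C[C@H]1CC[C@@H]2[C@H](C=C[C@@H]([C@H](C)C=C)[C@@]2(C)C=O)C1 | intermediate
19 | bromoacetyl bromide | BrCC(Br)=O | starting material
20 | (R)-4-benzyl-3-(2-bromoacetyl)-1,3-oxazolidin-2-one | BrCC(=O)N1C(=O)OC[C@H]1Cc1ccccc1 | intermediate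
21 | diethyl {2-[(4R)-4-benzyl-2-oxo-1,3-oxazolidin-3-yl]-2-oxoethyl}phosphonate | CCOP(=O)(OCC)CC(=O)N1C(=O)OC[C@H]1Cc1ccccc1 | intermediate
22 | methyl (3R)-3-hydroxybutanoate | C[C@@H](O)CC(=O)OC | starting material
23 | methyl (3R)-3-[(tert-butyldimethylsilyl)oxy]butanoate | C[C@@H](O[Si](C)(C)C(C)(C)C)CC(=O)OC | intermediate
24 | (3R)-3-[(tert-butyldimethylsilyl)oxy]butanal | C[C@@H](O[Si](C)(C)C(C)(C)C)CC=O | intermediate
25 | (R)-4-benzyl-3-[(2E,5R)-5-[(tert-butyldimethylsilyl)oxy]hex-2-enoyl]-1,3-oxazolidin-2-one | C[C@@H](O[Si](C)(C)C(C)(C)C)C/C=C/C(=O)N1C(=O)OC[C@H]1Cc1ccccc1 | intermediate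
26 | but-3-en-2-one | C=CC(C)=O | starting material
27 | 2-[(triisopropylsilyl)oxy]buta-1,3-diene | C=CC(=C)O[Si](C(C)C)(C(C)C)C(C)C | intermediate
28 | (R)-4-benzyl-3-{[(1R,6R)-6-[(2R)-2-(TBS-oxy)propyl]-4-(TIPS-oxy)cyclohex-3-en-1-yl]carbonyl}-1,3-oxazolidin-2-one | CC(C)[Si](OC1=CC[C@@H](C(=O)N2C(=O)OC[C@H]2Cc2ccccc2)[C@H](C[C@@H](C)O[Si](C)(C)C(C)(C)C)C1)(C(C)C)C(C)C | intermediate
29 | methyl (1R,6R)-6-[(2R)-2-(TBS-oxy)propyl]-4-(TIPS-oxy)cyclohex-3-ene-1-carboxylate | CC(C)[Si](OC1=CC[C@@H](C(=O)OC)[C@H](C[C@@H](C)O[Si](C)(C)C(C)(C)C)C1)(C(C)C)C(C)C | intermediate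
30 | methyl (1S,6R)-6-[(2R)-2-(TBS-oxy)propyl]-4-oxocyclohex-2-ene-1-carboxylate | O=C1C=C[C@@H](C(=O)OC)[C@H](C[C@@H](C)O[Si](C)(C)C(C)(C)C)C1 | intermediate
31 | methyl (6R)-4-oxo-3-(prop-2-en-1-yl)-6-[(2R)-2-(TBS-oxy)propyl]cyclohex-1-ene-1-carboxylate (C3 epimers) | C=CCC1C=C(C(=O)OC)[C@H](C[C@@H](C)O[Si](C)(C)C(C)(C)C)CC1=O | intermediate
32 | methyl (3R,6R)-3-methyl-4-oxo-3-(prop-2-en-1-yl)-6-[(2R)-2-(TBS-oxy)propyl]cyclohex-1-ene-1-carboxylate | C=CC[C@]1(C)C=C(C(=O)OC)[C@H](C[C@@H](C)O[Si](C)(C)C(C)(C)C)CC1=O | intermediate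
33 | methyl propiolate | C#CC(=O)OC | starting material
34 | methyl (3R,4S,6R)-4-hydroxy-4-(3-methoxy-3-oxoprop-1-yn-1-yl)-3-methyl-3-(prop-2-en-1-yl)-6-[(2R)-2-(TBS-oxy)propyl]cyclohex-1-ene-1-carboxylate | C=CC[C@]1(C)C=C(C(=O)OC)[C@H](C[C@@H](C)O[Si](C)(C)C(C)(C)C)C[C@@]1(O)C#CC(=O)OC | intermediate
35 | methyl (5S,6R,9R)-4-methoxy-6-methyl-2-oxo-6-(prop-2-en-1-yl)-9-[(2R)-2-(TBS-oxy)propyl]-1-oxaspiro[4.5]deca-3,7-diene-8-carboxylate | C=CC[C@]1(C)C=C(C(=O)OC)[C@H](C[C@@H](C)O[Si](C)(C)C(C)(C)C)C[C@]12OC(=O)C=C2OC | intermediate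
36 | (5S,6R,9R)-8-(hydroxymethyl)-4-methoxy-6-methyl-6-(prop-2-en-1-yl)-9-[(2R)-2-(TBS-oxy)propyl]-1-oxaspiro[4.5]deca-3,7-dien-2-one | C=CC[C@]1(C)C=C(CO)[C@H](C[C@@H](C)O[Si](C)(C)C(C)(C)C)C[C@]12OC(=O)C=C2OC | intermediate
37 | (5S,6R,9R)-8-[(TBS-oxy)methyl]-4-methoxy-6-methyl-6-(prop-2-en-1-yl)-9-[(2R)-2-(TBS-oxy)propyl]-1-oxaspiro[4.5]deca-3,7-dien-2-one (fragment B) | C=CC[C@]1(C)C=C(CO[Si](C)(C)C(C)(C)C)[C@H](C[C@@H](C)O[Si](C)(C)C(C)(C)C)C[C@]12OC(=O)C=C2OC | intermediate
38 | carbinol joining tetronate C3 of 37 to the former formyl carbon of 18 (carbinol epimers) | C=CC[C@]1(C)C=C(CO[Si](C)(C)C(C)(C)C)[C@H](C[C@@H](C)O[Si](C)(C)C(C)(C)C)C[C@]12OC(=O)C(C(O)[C@@]3(C)[C@@H]4CC[C@H](C)C[C@H]4C=C[C@H]3[C@H](C)C=C)=C2OC | intermediate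
39 | 3-(decalin-1-carbonyl)-4-methoxy spirotetronate (ketone of 38) with vinyl and allyl termini | C=CC[C@]1(C)C=C(CO[Si](C)(C)C(C)(C)C)[C@H](C[C@@H](C)O[Si](C)(C)C(C)(C)C)C[C@]12OC(=O)C(C(=O)[C@@]3(C)[C@@H]4CC[C@H](C)C[C@H]4C=C[C@H]3[C@H](C)C=C)=C2OC | intermediate
40 | 11-membered (E)-macrocycle, bis-TBS ether, methyl tetronate | C[C@H]1CC[C@@H]2[C@H](C=C[C@H]3[C@H](C)/C=C/C[C@]4(C)C=C(CO[Si](C)(C)C(C)(C)C)[C@H](C[C@@H](C)O[Si](C)(C)C(C)(C)C)C[C@]45OC(=O)C(=C5OC)C(=O)[C@@]23C)C1 | intermediate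
41 | 11-membered (E)-macrocycle, bis-TBS ether, free 3-acyl tetronic acid | C[C@H]1CC[C@@H]2[C@H](C=C[C@H]3[C@H](C)/C=C/C[C@]4(C)C=C(CO[Si](C)(C)C(C)(C)C)[C@H](C[C@@H](C)O[Si](C)(C)C(C)(C)C)C[C@]45OC(=O)C(=C5O)C(=O)[C@@]23C)C1 | intermediate
42 | target compound (CNP0189906.1) | C[C@H]1CC[C@@H]2[C@H](C=C[C@H]3[C@H](C)/C=C/C[C@]4(C)C=C(CO)[C@H](C[C@@H](C)O)C[C@]45OC(=O)C(=C5O)C(=O)[C@@]23C)C1 | target

**Step count**

Total: 32 steps. Longest linear sequence: 17 steps (steps 15, 16, 17, then 19 to 32; 22 → 42), which is 53% of the total. Fragment A needs 12 steps in two branches (steps 1–5 and 6–8, joined in step 9); fragment B needs 15 steps including two reagent branches (steps 13–14 and 18).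

**Steps most likely to fail**

Step 12 (intramolecular Diels–Alder). The catalyst has to override the tether methyl group, which prefers the equatorial position of the chair‑like tether and so favours the diastereomeric decalin; the dr may be modest, the assigned catalyst sense rests on the usual pre‑transition‑state model (the antipodal catalyst is equally available), and the skipped diene is acid‑sensitive.

Step 30 (ring‑closing metathesis). An 11‑membered ring next to two quaternary centres may close slowly, dimerise, or give the (Z) alkene. Fallback: it sets out from aldehyde 18 and spirotetronate 37 and comes back at macrocycle 40. The (E) alkene is made first by intermolecular cross‑metathesis (RuCl2(=CH-C6H4-2-O-i-Pr)(H2IMes), second‑generation Hoveyda–Grubbs catalyst, CH2Cl2, 40 °C, excess 37) to give the open‑chain aldehyde–tetronate F1. The ring is then closed at the other end by intramolecular addition of the C3‑lithiated tetronate to the non‑enolisable aldehyde (LiN(i-Pr)2, THF, −78 °C, high dilution) to give the macrocyclic carbinol F2. Dess–Martin oxidation of F2 gives 40.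

Step 23 (quaternary centre by dienolate methylation). O‑ or γ‑alkylation and imperfect facial selectivity are possible. Fallback: it sets out from enone ester 30 and comes back at ketone 32. Compound 30 is methylated first (NaH, MeI) to the 3‑methyl keto ester F3. O‑acylation of its extended enolate (KN(SiMe3)2, allyl chloroformate, THF, −78 °C) gives the allyl dienyl carbonate F4. Decarboxylative asymmetric allylation (Pd2(dba)3, a zerovalent palladium source, with (S)-t-Bu-PHOX, toluene, 30 °C) then delivers the allyl group under catalyst control, cis to the side chain, to give 32.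

**Further compounds**

F1 | step 30 | (E) cross-metathesis product of 18 and 37 (decalin aldehyde linked to the spirotetronate) | C[C@H]1CC[C@@H]2[C@H](C=C[C@@H]([C@H](C)/C=C/C[C@]3(C)C=C(CO[Si](C)(C)C(C)(C)C)[C@H](C[C@@H](C)O[Si](C)(C)C(C)(C)C)C[C@]34OC(=O)C=C4OC)[C@@]2(C)C=O)C1
F2 | step 30 | macrocyclic carbinol (alcohol corresponding to 40, carbinol epimers) | C[C@H]1CC[C@@H]2[C@H](C=C[C@H]3[C@H](C)/C=C/C[C@]4(C)C=C(CO[Si](C)(C)C(C)(C)C)[C@H](C[C@@H](C)O[Si](C)(C)C(C)(C)C)C[C@]45OC(=O)C(=C5OC)C(O)[C@@]23C)C1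
F3 | step 23 | methyl (6R)-3-methyl-4-oxo-6-[(2R)-2-(TBS-oxy)propyl]cyclohex-1-ene-1-carboxylate (C3 epimers) | CC1C=C(C(=O)OC)[C@H](C[C@@H](C)O[Si](C)(C)C(C)(C)C)CC1=O
F4 | step 23 | methyl (6R)-3-methyl-4-{[(prop-2-en-1-yloxy)carbonyl]oxy}-6-[(2R)-2-(TBS-oxy)propyl]cyclohexa-1,3-diene-1-carboxylate | C=CCOC(=O)OC1=C(C)C=C(C(=O)OC)[C@H](C[C@@H](C)O[Si](C)(C)C(C)(C)C)C1
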